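**Plan**

- Retrosynthesis: the two formyl C–C bonds (C3–CHO on ring A, C3'–CHO on ring B) are cut first. Ring A is then opened at C1–C2 and C5–C6, leaving a but-2-ynoate on O5' of ring B and a 1,3-dioxygenated ketene acetal diene. Last come the O5'–acyl bond and the C5'–O bond.
- Forward: ring B is taken from orsellinic acid (benzylation, para-hydroxylation) and the slim acetylenic acid is esterified onto O5'. Ring A is built on that ester by (4+2) cycloaddition and aromatization, both formyl groups enter together, and hydrogenolysis ends the route.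
- Enabling feature: ring A carries C2–OH and C4–OMe in a 1,3-relationship, with C6–CH3 next to the carboxyl-bearing C1. C2–C3–C4–C5 therefore map onto the diene (silyloxy carbon = C2, methoxy carbon = C4) and C1/C6 onto the two alkyne carbons. Because the ester exists before ring A does, no di-ortho-substituted acid ever has to acylate a hindered phenol.
- Stereochemistry: the target has no stereocentre. Control is regiochemical only (cycloaddition orientation, ortho-formylation, O5' versus O4' acylation), and the single stereocentre of the transient cycloadduct is erased on aromatization.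

Key step: step 5

Remark on the chemistry: diene 11 is used as whatever ketene acetal isomer (or mixture) the silylation gives. This geometry is lost on aromatization, so its SMILES carries no double-bond descriptor; cycloadduct 13 is racemic.

**Route**

Step 1
Reactants: 1 orsellinic acid (2,4-dihydroxy-6-methylbenzoic acid)
Product: 3 benzyl 4-(benzyloxy)-2-hydroxy-6-methylbenzoate, via benzyl orsellinate 2 (not isolated)
Conditions: BnBr (2.1 equiv), K2CO3, DMF, rt
Reagents that add atoms: benzyl bromide, BrCc1ccccc1
Why: Williamson-type O-alkylation in which the carboxylate and then the acidic, non-chelated C4 phenol are benzylated, while the C2 phenol, hydrogen-bonded to the ester carbonyl, should stay free at room temperature.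

Step 2
Reactants: 3 benzyl 4-(benzyloxy)-2-hydroxy-6-methylbenzoate
Product: 5 benzyl 4-(benzyloxy)-2,5-dihydroxy-6-methylbenzoate, via potassium aryl sulfate 4 (not isolated)
Conditions: K2S2O8, aq NaOH–pyridine, 0 °C → rt; then aq HCl, 70 °C, under N2
Reagents that add atoms: potassium peroxodisulfate, [K+].[K+].[O-]S(=O)(=O)OOS(=O)(=O)[O-]
Why: Elbs persulfate oxidation, in which the phenoxide of 3 attacks the peroxide oxygen through the only free para carbon (C5) and acid hydrolysis of sulfate 4 frees the quinol; 2-hydroxy-4-alkoxy aryl carbonyl compounds are classical substrates and the hindered, phenoxide-flanked benzyl ester should resist saponification.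

Step 3
Reactants: 5 benzyl 4-(benzyloxy)-2,5-dihydroxy-6-methylbenzoate; 6 but-2-ynoic acid
Product: 8 benzyl 4-(benzyloxy)-5-(but-2-ynoyloxy)-2-hydroxy-6-methylbenzoate, via O-acylisourea 7 (not isolated)
Conditions: DCC, DMAP (cat.), CH2Cl2, 0 °C → rt
Reagents that add atoms: none
Why: Steglich esterification in which the linear acetylenic acid acylates the non-chelated C5 phenol despite its two ortho neighbours, while the C2 phenol, locked in a hydrogen bond to the benzyl ester, is left alone, as is usual in acylations of orsellinate phenols.

Step 4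
Reactants: 9 methyl (E)-3-methoxybut-2-enoate
Product: 11 1,3-dimethoxy-1-(trimethylsilyloxy)buta-1,3-diene, via lithium dienolate 10 (not isolated)
Conditions: LiN(iPr)2, THF, −78 °C; Me3SiCl, −78 °C → rt; non-aqueous work-up, distillation
Reagents that add atoms: chlorotrimethylsilane, C[Si](C)(C)Cl
Why: γ-deprotonation of the vinylogous carbonate gives the extended dienolate, which Me3SiCl traps on oxygen (silyl ketene acetal formation), the standard preparation of this diene.

Step 5
Reactants: 8 benzyl 4-(benzyloxy)-5-(but-2-ynoyloxy)-2-hydroxy-6-methylbenzoate; 11 1,3-dimethoxy-1-(trimethylsilyloxy)buta-1,3-diene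
Product: 15 benzyl 4-(benzyloxy)-2-hydroxy-5-[(2-hydroxy-4-methoxy-6-methylbenzoyl)oxy]-6-methylbenzoate, via O-silylated ynoate 12 (not isolated), via cyclohexadiene cycloadduct 13 (not isolated), via arene bis(trimethylsilyl ether) 14 (not isolated)
Conditions: 11 (3.5 equiv, two portions), toluene, 120 °C, sealed tube; then 1 M HCl, THF, rt
Reagents that add atoms: none
Why: The electron-rich ketene acetal diene 11 and the electron-poor ynoate undergo a thermal, suprafacial normal-demand Diels–Alder reaction (a (4+2) cycloaddition that is probably asynchronous, with Mukaiyama–Michael character), after a first equivalent of 11 has silylated the chelated C2' phenol of 8 to give 12. Ring A closes as a six-membered carbocycle in one intermolecular cycloaddition that forms C5–C6 (diene CH2 to the methyl-bearing alkyne carbon) and C1–C2 (acetal carbon to the ester-bearing alkyne carbon); cyclohexa-1,4-diene 13 should then lose methanol across the ring to give arene 14, and dilute acid removes both silyl groups. The closest known reaction type is the cycloaddition of 1,3-dioxygenated ketene silyl acetal dienes with acetylenic esters to give resorcylate ethers, in which β-methyl ynoates are slow, hence the excess diene, the prolonged heating and the aryl ester, which lowers the alkyne LUMO more than an alkyl ester would. The only new stereocentre, the ketal carbon of 13, is formed racemic and vanishes on aromatization, so nothing has to control it. The step needs regioselectivity, which the matched polarisation secures (largest HOMO coefficient at the diene CH2, largest LUMO coefficient at the ynoate β-carbon), and it needs methanol rather than silanol to be expelled, which is secured because the silyloxy group is cleaved only on work-up, where a remaining hemiketal can collapse only to the phenol.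

Step 6
Reactants: 15 benzyl 4-(benzyloxy)-2-hydroxy-5-[(2-hydroxy-4-methoxy-6-methylbenzoyl)oxy]-6-methylbenzoate
Product: 17 benzyl 4-(benzyloxy)-3-formyl-5-[(3-formyl-2-hydroxy-4-methoxy-6-methylbenzoyl)oxy]-2-hydroxy-6-methylbenzoate, via bis(hydroxymethyl) depside 16 (not isolated)
Conditions: MgCl2, Et3N, (CH2O)n, MeCN, reflux; then aq HCl
Reagents that add atoms: paraformaldehyde (as formaldehyde), C=O
Why: magnesium-mediated ortho-formylation (Casnati–Skattebøl reaction), in which each magnesium phenoxide delivers formaldehyde to its only free ortho carbon (C3 on ring A, C3' on ring B) and a second formaldehyde oxidises the benzylic alkoxide by hydride transfer, while the benzyl group kept on O4' rules out acyl migration from O5' to O4' in the basic medium.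

Step 7
Reactants: 17 benzyl 4-(benzyloxy)-3-formyl-5-[(3-formyl-2-hydroxy-4-methoxy-6-methylbenzoyl)oxy]-2-hydroxy-6-methylbenzoate
Product: 19 target, via mono-benzyl ether acid 18 (not isolated)
Conditions: H2 (1 atm), 10% Pd/C, EtOAc, rt, stopped after uptake of two equivalents
Reagents that add atoms: none
Why: catalytic hydrogenolysis of the benzyl ester and the aryl benzyl ether, which should outpace reduction of the two formyl groups because each is held in a hydrogen bond to an ortho hydroxyl and the neutral solvent disfavours benzylic C–O reduction of the aldehydes.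

**Compound list**

1 | orsellinic acid (2,4-dihydroxy-6-methylbenzoic acid) | Cc1cc(O)cc(O)c1C(=O)O | starting material
2 | benzyl 2,4-dihydroxy-6-methylbenzoate (benzyl orsellinate) | Cc1cc(O)cc(O)c1C(=O)OCc1ccccc1 | intermediate
3 | benzyl 4-(benzyloxy)-2-hydroxy-6-methylbenzoate | Cc1cc(OCc2ccccc2)cc(O)c1C(=O)OCc1ccccc1 | intermediate
4 | benzyl 4-(benzyloxy)-2-hydroxy-6-methyl-5-(sulfonatooxy)benzoate, potassium salt | [K+].[O-]S(=O)(=O)Oc1c(C)c(C(=O)OCc2ccccc2)c(O)cc1OCc1ccccc1 | intermediate
5 | benzyl 4-(benzyloxy)-2,5-dihydroxy-6-methylbenzoate | Cc1c(O)c(OCc2ccccc2)cc(O)c1C(=O)OCc1ccccc1 | intermediate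
6 | but-2-ynoic acid | CC#CC(=O)O | starting material
7 | O-(but-2-ynoyl)-N,N'-dicyclohexylisourea | CC#CC(=O)OC(=NC1CCCCC1)NC1CCCCC1 | intermediate
8 | benzyl 4-(benzyloxy)-5-(but-2-ynoyloxy)-2-hydroxy-6-methylbenzoate | CC#CC(=O)Oc1c(C)c(C(=O)OCc2ccccc2)c(O)cc1OCc1ccccc1 | intermediate
9 | methyl (E)-3-methoxybut-2-enoate | CO/C(C)=C/C(=O)OC | starting material
10 | lithium 1,3-dimethoxybuta-1,3-dien-1-olate | [Li+].C=C(OC)C=C([O-])OC | intermediate
11 | 1,3-dimethoxy-1-(trimethylsilyloxy)buta-1,3-diene (ketene acetal geometry as formed) | C=C(OC)C=C(OC)O[Si](C)(C)C | intermediate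
12 | benzyl 4-(benzyloxy)-5-(but-2-ynoyloxy)-6-methyl-2-(trimethylsilyloxy)benzoate | CC#CC(=O)Oc1c(C)c(C(=O)OCc2ccccc2)c(O[Si](C)(C)C)cc1OCc1ccccc1 | intermediate
13 | benzyl 4-(benzyloxy)-5-{[4,6-dimethoxy-2-methyl-6-(trimethylsilyloxy)cyclohexa-1,4-diene-1-carbonyl]oxy}-6-methyl-2-(trimethylsilyloxy)benzoate (racemic) | COC1=CC(OC)(O[Si](C)(C)C)C(C(=O)Oc2c(C)c(C(=O)OCc3ccccc3)c(O[Si](C)(C)C)cc2OCc2ccccc2)=C(C)C1 | intermediate
14 | benzyl 4-(benzyloxy)-5-{[4-methoxy-6-methyl-2-(trimethylsilyloxy)benzoyl]oxy}-6-methyl-2-(trimethylsilyloxy)benzoate | COc1cc(C)c(C(=O)Oc2c(C)c(C(=O)OCc3ccccc3)c(O[Si](C)(C)C)cc2OCc2ccccc2)c(O[Si](C)(C)C)c1 | intermediate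
15 | benzyl 4-(benzyloxy)-2-hydroxy-5-[(2-hydroxy-4-methoxy-6-methylbenzoyl)oxy]-6-methylbenzoate | COc1cc(C)c(C(=O)Oc2c(C)c(C(=O)OCc3ccccc3)c(O)cc2OCc2ccccc2)c(O)c1 | intermediate
16 | benzyl 4-(benzyloxy)-2-hydroxy-3-(hydroxymethyl)-5-{[2-hydroxy-3-(hydroxymethyl)-4-methoxy-6-methylbenzoyl]oxy}-6-methylbenzoate | COc1cc(C)c(C(=O)Oc2c(C)c(C(=O)OCc3ccccc3)c(O)c(CO)c2OCc2ccccc2)c(O)c1CO | intermediate
17 | benzyl 4-(benzyloxy)-3-formyl-5-[(3-formyl-2-hydroxy-4-methoxy-6-methylbenzoyl)oxy]-2-hydroxy-6-methylbenzoate | COc1cc(C)c(C(=O)Oc2c(C)c(C(=O)OCc3ccccc3)c(O)c(C=O)c2OCc2ccccc2)c(O)c1C=O | intermediate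
18 | 4-(benzyloxy)-3-formyl-5-[(3-formyl-2-hydroxy-4-methoxy-6-methylbenzoyl)oxy]-2-hydroxy-6-methylbenzoic acid | COc1cc(C)c(C(=O)Oc2c(C)c(C(=O)O)c(O)c(C=O)c2OCc2ccccc2)c(O)c1C=O | intermediate
19 | 3-formyl-5-[(3-formyl-2-hydroxy-4-methoxy-6-methylbenzoyl)oxy]-2,4-dihydroxy-6-methylbenzoic acid | COc1cc(C)c(C(=O)Oc2c(C)c(C(=O)O)c(O)c(C=O)c2O)c(O)c1C=O | target

**Step count**

Total: 7 steps. Longest linear sequence: 6 steps (steps 1, 2, 3, 5, 6, 7 from orsellinic acid); the diene branch adds step 4.

**Steps most likely to fail**

Step 5. The β-methyl ynoate may cycloadd so slowly that thermal decomposition and adventitious hydrolysis of the diene outrun ring formation, or the cycloadduct may aromatize with loss of silanol instead of methanol. The fallback gives up building ring A and attaches it ready-made. It sets out from quinol 5, which would be acylated at the non-chelated O5 with commercially available 2-hydroxy-4-methoxy-6-methylbenzoic acid (everninic acid) under trifluoroacetic anhydride activation in toluene at room temperature. The mixed anhydride 2-hydroxy-4-methoxy-6-methylbenzoic trifluoroacetic anhydride F1 forms in the flask and transfers the aroyl group to O5, the classical esterification for hindered depsides. The route is rejoined at 15.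

Step 6. Formylation may stall on one of the two chelated, ester-deactivated phenols, stop at the hydroxymethyl stage, or be accompanied by cleavage of the aryl ester by magnesium alkoxides. The fallback replaces the base-mediated, magnesium-templated process by an acidic electrophilic one, a Rieche formylation. It sets out from 15, which is treated with Cl2CHOMe and TiCl4 in CH2Cl2 at −78 → 0 °C. The titanium phenoxides direct the electrophile to C3 and C3', giving benzyl 4-(benzyloxy)-3-[chloro(methoxy)methyl]-5-({3-[chloro(methoxy)methyl]-2-hydroxy-4-methoxy-6-methylbenzoyl}oxy)-2-hydroxy-6-methylbenzoate F2. This is hydrolysed on aqueous work-up, and the route is rejoined at 17.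

Step 2. Conversion may stay low in the heterogeneous alkaline medium, and prolonged exposure may bring saponification of the benzyl ester or oxidative degradation of the electron-rich ring. The fallback installs the C5 oxygen through a quinone instead of a sulfate. It sets out from 3, which undergoes Teuber oxidation with K2[ON(SO3)2] (potassium nitrosodisulfonate) in acetone–aqueous KH2PO4 at room temperature. This should give benzyl 4-(benzyloxy)-2-methyl-3,6-dioxocyclohexa-1,4-diene-1-carboxylate F3. Reduction with Na2S2O4 in EtOAc–water then returns the route to quinol 5.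

**Further compounds**

F1 | step 5 | 2-hydroxy-4-methoxy-6-methylbenzoic trifluoroacetic anhydride | COc1cc(C)c(C(=O)OC(=O)C(F)(F)F)c(O)c1
F2 | step 6 | benzyl 4-(benzyloxy)-3-[chloro(methoxy)methyl]-5-({3-[chloro(methoxy)methyl]-2-hydroxy-4-methoxy-6-methylbenzoyl}oxy)-2-hydroxy-6-methylbenzoate (configuration at the two chloro ether carbons undefined) | COc1cc(C)c(C(=O)Oc2c(C)c(C(=O)OCc3ccccc3)c(O)c(C(Cl)OC)c2OCc2ccccc2)c(O)c1C(Cl)OC
F3 | step 2 | benzyl 4-(benzyloxy)-2-methyl-3,6-dioxocyclohexa-1,4-diene-1-carboxylate | O=C1C=C(OCc2ccccc2)C(=O)C(C)=C1C(=O)OCc1ccccc1
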